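**Retrosynthetic overview**

1. The butenolide is attached last: C12–C13 by B-alkyl Suzuki–Miyaura coupling with 4-bromofuran-2(5H)-one, C9–C11 by Stille vinylation of a C9 enol triflate.
2. 2α-OH comes from a C2 ketone by equatorial hydride delivery; 19-OAc comes from selective acetylation of a 6α,19-diol.
3. Key disconnection, C19–O: the C19 oxygen and the C4 quaternary stereocentre come from a 6α-silyloxy-directed C–H oxygenation of one methyl of a C4 gem-dimethyl group (C6 is set in the same flask).
4. The enol triflate comes from conjugate reduction/O-triflation of a cis-fused enedione, itself made by an enantioselective Diels–Alder reaction of 2,6-dimethylbenzoquinone with the silyl dienol ether of mesityl oxide (sets C5 and C10).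
5. Ring order: ring B (the quinone) is present first, ring A is closed by the Diels–Alder reaction, and the butenolide ring is brought in preformed at the end.

Convention: decalin compounds are named with the carbon numbers of the target (labdane numbering: C1–C5 and C10 = ring A; C5–C10 = ring B; C4 quaternary; C17 = methyl on C8; C18 = α-carbon on C4; C19 = β-carbon on C4; C20 = methyl on C10; C11–C16 = side chain); β is the face carrying H-5 and C-20, α the other face.

Assumption: the SMILES is taken as drawn, i.e. a cis-fused decalin (H-5 and C-20 both β) with 2R,4S,5S,6S,10S configuration (2α-OH, 6α-OH, acetoxy on the β-carbon of C4).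

Assumption: the (R)-oxazaborolidinium catalyst is written for step 2; I could not fix its sense of induction from memory, so if the first run gives the mirror-image adduct the (S)-catalyst is used with no other change.

**Route**

Step 1
Reactants: 1 mesityl oxide (4-methylpent-3-en-2-one)
Product: 3 triisopropyl[(4-methylpenta-1,3-dien-2-yl)oxy]silane, via lithium dienolate 2 (not isolated)
Conditions: LiN(i-Pr)2, THF, −78 °C; then i-Pr3SiOTf, −78 to 0 °C
Reagents that add atoms: triisopropylsilyl trifluoromethanesulfonate, CC(C)[Si](C(C)C)(C(C)C)OS(=O)(=O)C(F)(F)F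
Why: Kinetic deprotonation of the methyl ketone at its α′-methyl group by the hindered amide base and O-silylation of the cross-conjugated enolate (silyl enol ether formation) give the 2-silyloxydiene; no stereocentre is formed.

Step 2
Reactants: 3 triisopropyl[(4-methylpenta-1,3-dien-2-yl)oxy]silane; 4 2,6-dimethyl-1,4-benzoquinone
Product: 5 cis-fused enedione adduct (4aR,8aS)-4,4,7,8a-tetramethyl-2-(triisopropylsilyloxy)-1,4,4a,8a-tetrahydronaphthalene-5,8-dione
Conditions: (R)-3,3-diphenyl-1-(2-methylphenyl)tetrahydro-1H,3H-pyrrolo[1,2-c][1,3,2]oxazaborole (20 mol %) + (CF3SO2)2NH (20 mol %), CH2Cl2, −78 to −40 °C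
Reagents that add atoms: none
Why: Enantioselective Diels–Alder reaction under chiral oxazaborolidinium Lewis acid catalysis: the catalyst binds the quinone oxygen flanked by two C–H groups, so the nucleophilic CH2 terminus of the diene bonds to the methyl-bearing carbon (C10) and the hindered CMe2 terminus to the CH carbon (C5); suprafacial addition makes H-5 and the C-10 methyl cis, and the catalyst's face selection fixes their absolute configuration.

Step 3
Reactants: 5 cis-fused enedione adduct
Product: 7 enol triflate ketone (C8=C9–OTf; 6-oxo; C2=C3 silyl enol ether kept), via potassium enolate 6 (not isolated)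
Conditions: KBH(s-Bu)3 (1.05 equiv), THF, −78 °C; then N-(5-chloropyridin-2-yl)bis(trifluoromethanesulfonyl)imide, −78 to 0 °C
Reagents that add atoms: N-(5-chloropyridin-2-yl)bis(trifluoromethanesulfonyl)imide (Comins' reagent), FC(F)(F)S(=O)(=O)N(c1ccc(Cl)cn1)S(=O)(=O)C(F)(F)F
Why: Conjugate (1,4) reduction of the enedione by the bulky borohydride puts hydride on the unsubstituted C7 and gives the C9 enolate regiospecifically (C10 is quaternary, so it can only be C8=C9), and O-triflation (enol triflate synthesis) traps it at low temperature before proton transfer; no new stereocentre.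

Step 4
Reactants: 7 enol triflate ketone
Product: 11 6α,19-dihydroxy-2-ketone enol triflate (4α-CH3; 4β-CH2OH), via hydrosilyl ether 8 (not isolated), via oxasilinane 9 (not isolated), via diol enol ether 10 (not isolated)
Conditions: Et2SiH2, [Ir(cod)OMe]2 (1 mol %), THF, rt, then volatiles removed; [Rh(cod)Cl]2 (2.5 mol %), Xantphos (6 mol %), norbornene, THF, 100 °C; then KHCO3, 30 % H2O2, THF/MeOH, 50 °C; then 1 M HCl, THF, rt
Reagents that add atoms: hydrogen peroxide, OO
Why: Proposed new method: a 6α-silyloxy-directed δ-C–H oxygenation that tells the two methyl groups on C4 apart and so creates the C19–O bond and the C4 quaternary stereocentre in one flask; iridium-catalysed hydrosilylation of the C6 ketone delivers hydride to the convex β-face (the α-face is screened by C4 and ring A) and leaves a 6α-OSiEt2H group, which can only sit on the outside of the cis-decalin; the rhodium silyl species then cleaves the nearest primary C–H bond, and only the β-methyl (C19; torsions O6–C6–C5–C4 and C6–C5–C4–C19 gauche with opposite sign) can close a chair-like six-membered oxasilinane, whereas C18 would need a twisted ring and C17 and C20 lie anti to O6; Tamao–Fleming oxidation replaces C–Si by C–O with retention and dilute acid frees the C2 ketone; closest known reaction type: rhodium/Xantphos-catalysed δ-C–H silylation of diethyl(hydrido)silyl ethers followed by Tamao–Fleming oxidation to 1,4-diols, which to my knowledge has not been used to choose between the methyls of a ring gem-dimethyl group on a cis-decalin.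

Step 5
Reactants: 11 6α,19-dihydroxy-2-ketone enol triflate
Product: 12 19-acetoxy-6α-hydroxy-2-ketone enol triflate
Conditions: Ac2O (1.2 equiv), pyridine, CH2Cl2, 0 °C
Reagents that add atoms: acetic anhydride, CC(=O)OC(C)=O
Why: Chemoselective esterification: the primary C19 hydroxyl is acylated much faster than the secondary 6α-hydroxyl, which is crowded by the C4 quaternary carbon; no stereocentre is touched.

Step 6
Reactants: 12 19-acetoxy-6α-hydroxy-2-ketone enol triflate
Product: 13 19-acetoxy-2α,6α-diol enol triflate
Conditions: LiBH(s-Bu)3 (2.5 equiv), THF, −78 °C; then H2O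
Reagents that add atoms: none
Why: Kinetically controlled ketone reduction by a bulky trialkylborohydride: with the 6α-hydroxyl on the outside of the cis-decalin, ring A is a chair in which the α-axial approach to C2 is blocked by the syn-axial C18 methyl and the C10–C9 bond, so hydride enters equatorially from the β-face and gives the axial 2α-alcohol (2S); the neopentyl acetate and the enol triflate are untouched at −78 °C.

Step 7
Reactants: 13 19-acetoxy-2α,6α-diol enol triflate
Product: 14 19-acetoxy-9-vinyl-C8=C9-decalin-2α,6α-diol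
Conditions: CH2=CHSnBu3, Pd(PPh3)4 (5 mol %), LiCl, THF, 65 °C
Reagents that add atoms: tributyl(vinyl)stannane, C=C[Sn](CCCC)(CCCC)CCCC
Why: Stille cross-coupling (oxidative addition of zerovalent palladium into the C–OTf bond, transmetalation, reductive elimination) forms C9–C11 and keeps the double bond at C8=C9; free hydroxyls and the acetate are tolerated and no stereocentre is touched.

Step 8
Reactants: 14 19-acetoxy-9-vinyl-C8=C9-decalin-2α,6α-diol; 15 4-bromofuran-2(5H)-one
Product: 17 target (2R,4S,5S,6S,10S)-19-acetoxy-2,6-dihydroxylabda-8,13-dien-15,16-olide, via alkylborane 16 (not isolated)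
Conditions: 9-borabicyclo[3.3.1]nonane (3.5 equiv), THF, 0 °C to rt; then 15, Pd(dppf)Cl2 (10 mol %), AsPh3, K3PO4 (3 M aq.), DMF, rt
Reagents that add atoms: none
Why: Anti-Markovnikov hydroboration occurs only at the monosubstituted vinyl group (the tetrasubstituted C8=C9 bond is inert), and B-alkyl Suzuki–Miyaura coupling of the primary alkylborane with the β-bromobutenolide joins C12 to C13 under mild base; no stereocentre is formed or touched.

**Compound list**

1 | mesityl oxide (4-methylpent-3-en-2-one) | CC(=O)C=C(C)C | starting material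
2 | lithium 4-methylpenta-1,3-dien-2-olate | [Li+].[O-]C(=C)C=C(C)C | intermediate
3 | triisopropyl[(4-methylpenta-1,3-dien-2-yl)oxy]silane | C=C(O[Si](C(C)C)(C(C)C)C(C)C)C=C(C)C | intermediate
4 | 2,6-dimethyl-1,4-benzoquinone | CC1=CC(=O)C=C(C)C1=O | starting material
5 | cis-fused enedione adduct (4aR,8aS)-4,4,7,8a-tetramethyl-2-(triisopropylsilyloxy)-1,4,4a,8a-tetrahydronaphthalene-5,8-dione | CC1(C)C=C(O[Si](C(C)C)(C(C)C)C(C)C)C[C@]2(C)C(=O)C(C)=CC(=O)[C@H]12 | intermediate
6 | potassium enolate: C8=C9–OK enolate formed by hydride addition to C7 of the adduct; 6-oxo kept | CC1(C)C=C(O[Si](C(C)C)(C(C)C)C(C)C)C[C@]2(C)C([O-])=C(C)CC(=O)[C@H]12.[K+] | intermediate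
7 | enol triflate ketone (C8=C9–OTf; 6-oxo; C2=C3 silyl enol ether kept; 4,4-dimethyl; 5β-H; 10β-CH3) | CC1(C)C=C(O[Si](C(C)C)(C(C)C)C(C)C)C[C@]2(C)C(OS(=O)(=O)C(F)(F)F)=C(C)CC(=O)[C@H]12 | intermediate
8 | hydrosilyl ether: 6α-diethylsilyloxy (6β-H) derivative of the enol triflate | CC1(C)C=C(O[Si](C(C)C)(C(C)C)C(C)C)C[C@]2(C)C(OS(=O)(=O)C(F)(F)F)=C(C)C[C@H](O[SiH](CC)CC)[C@H]12 | intermediate
9 | oxasilinane: 6α-O–SiEt2–C19H2 ring closed on the β-methyl of C4 (4α-CH3 left) | CC[Si]3(CC)C[C@@]1(C)C=C(O[Si](C(C)C)(C(C)C)C(C)C)C[C@]2(C)C(OS(=O)(=O)C(F)(F)F)=C(C)C[C@H](O3)[C@H]12 | intermediate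
10 | diol enol ether: 6α,19-diol with C2=C3 triisopropylsilyl enol ether and C8=C9 enol triflate | OC[C@@]1(C)C=C(O[Si](C(C)C)(C(C)C)C(C)C)C[C@]2(C)C(OS(=O)(=O)C(F)(F)F)=C(C)C[C@H](O)[C@H]12 | intermediate
11 | 6α,19-dihydroxy-2-ketone enol triflate (4α-CH3; 4β-CH2OH) | OC[C@@]1(C)CC(=O)C[C@]2(C)C(OS(=O)(=O)C(F)(F)F)=C(C)C[C@H](O)[C@H]12 | intermediate
12 | 19-acetoxy-6α-hydroxy-2-ketone enol triflate | CC(=O)OC[C@@]1(C)CC(=O)C[C@]2(C)C(OS(=O)(=O)C(F)(F)F)=C(C)C[C@H](O)[C@H]12 | intermediate
13 | 19-acetoxy-2α,6α-diol enol triflate | CC(=O)OC[C@@]1(C)C[C@H](O)C[C@]2(C)C(OS(=O)(=O)C(F)(F)F)=C(C)C[C@H](O)[C@H]12 | intermediate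
14 | 19-acetoxy-9-vinyl-C8=C9-decalin-2α,6α-diol | CC(=O)OC[C@@]1(C)C[C@H](O)C[C@]2(C)C(C=C)=C(C)C[C@H](O)[C@H]12 | intermediate
15 | 4-bromofuran-2(5H)-one | BrC1=CC(=O)OC1 | starting material
16 | alkylborane: 12-(9-borabicyclo[3.3.1]nonan-9-yl) adduct of the vinyl compound (C9–CH2–CH2–B) | CC(=O)OC[C@@]1(C)C[C@H](O)C[C@]2(C)C(CCB3C4CCCC3CCC4)=C(C)C[C@H](O)[C@H]12 | intermediate
17 | target (2R,4S,5S,6S,10S)-19-acetoxy-2,6-dihydroxylabda-8,13-dien-15,16-olide | CC(=O)OC[C@@]1(C)C[C@H](O)C[C@]2(C)C(CCC3=CC(=O)OC3)=C(C)C[C@H](O)[C@H]12 | target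

**Step count and risks**

Total step count: 8. Longest linear sequence: 8 steps (1 to 17).

The three steps most likely to fail:

Step 2. The diene carries a methyl group cis to the diene unit at its reacting terminus, so the cycloaddition may be slow, may stop at the open-chain Mukaiyama–Michael stage, or may lose enantioselectivity. The fallback sets out from 3 and 4 and gives up asymmetric catalysis for a racemic synthesis plus resolution. The ring is closed as a stepwise double Michael reaction (Mukaiyama–Michael addition, then intramolecular Michael addition) promoted by EtAlCl2 in CH2Cl2 at −78 °C, which gives 5 together with its mirror image, the enantiomeric adduct F1. The two are separated by preparative chromatography on a chiral stationary phase, and the route is rejoined at 5.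

Step 4 (the proposed new step). The risks are a wrong facial course of the hydrosilylation, insertion of rhodium into the enol triflate, attack on the wrong methyl group, or oxidation of the silyl enol ether during the Tamao–Fleming stage. The fallback uses known chemistry only: the C19 oxygen is brought in with the diene, so that the Diels–Alder reaction itself fixes C4. It sets out from 4. Propargyl alcohol is treated with MeMgBr and CuI (cat.) in THF to give, by anti-carbomagnesiation, the chelated (Z)-alkenylmagnesium alkoxide F2, which iodine converts into (Z)-3-iodo-2-methylprop-2-en-1-ol F3. Acetylation (Ac2O, pyridine) gives (Z)-3-iodo-2-methylprop-2-en-1-yl acetate F4. Stille coupling with tributyl(1-ethoxyvinyl)stannane (Pd(PPh3)4, CuI, DMF) gives (2Z)-4-ethoxy-2-methylpenta-2,4-dien-1-yl acetate F5. Diels–Alder reaction of F5 with 4 under the conditions of step 2 (endo transition state, so the cis CH2OAc group ends up on the face of H-5) gives the 19-acetoxy ethyl enol ether enedione F6. KBH(s-Bu)3 and then the pyridyl triflimide, as in step 3, give through the potassium enolate F7 the 19-acetoxy enol triflate ketone F8. NaBH4 (MeOH/CH2Cl2, −40 °C) reduces C6 from the convex β-face to the 6α-alcohol F9. Pyridinium p-toluenesulfonate in wet acetone then hydrolyses the ethyl enol ether to the C2 ketone, which is 12; the route continues with step 6.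

Step 8. The bromobutenolide is base-sensitive, the two free hydroxyls consume borane, and a hindered homoallylic alkylborane has to transmetalate. The fallback sets out from alkylborane 16 and builds the butenolide by conjugate addition and lactonisation instead of cross-coupling. Copper-catalysed syn-carbocupration of ethyl 4-hydroxybut-2-ynoate by 16 (CuOAc, P(OPh)3, KOt-Bu, dioxane; then t-BuOH) gives the (Z)-γ-hydroxy enoate F10, ethyl (2Z)-3-(hydroxymethyl)pent-2-enoate carrying the decalin at C5. Its hydroxyl and ester are cis, and it lactonises (pyridinium p-toluenesulfonate, toluene, 50 °C) to 17.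

**Further compounds**

F1 | step 2 | enantiomeric adduct (4aS,8aR)-4,4,7,8a-tetramethyl-2-(triisopropylsilyloxy)-1,4,4a,8a-tetrahydronaphthalene-5,8-dione | CC1(C)C=C(O[Si](C(C)C)(C(C)C)C(C)C)C[C@@]2(C)C(=O)C(C)=CC(=O)[C@@H]12
F2 | step 4 | (Z)-alkenylmagnesium alkoxide: bromomagnesium (Z)-3-(bromomagnesio)-2-methylprop-2-en-1-olate | Br[Mg]OC/C(C)=C\[Mg]Br
F3 | step 4 | (Z)-3-iodo-2-methylprop-2-en-1-ol | OC/C(C)=C\I
F4 | step 4 | (Z)-3-iodo-2-methylprop-2-en-1-yl acetate | CC(=O)OC/C(C)=C\I
F5 | step 4 | (2Z)-4-ethoxy-2-methylpenta-2,4-dien-1-yl acetate | CC(=O)OC/C(C)=C\C(=C)OCC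
F6 | step 4 | 19-acetoxy ethyl enol ether enedione (C2=C3–OEt; 4α-CH3; 4β-CH2OAc; 5β-H; 10β-CH3; 6,9-dione; C7=C8) | CC(=O)OC[C@@]1(C)C=C(OCC)C[C@]2(C)C(=O)C(C)=CC(=O)[C@H]12
F7 | step 4 | potassium enolate (C8=C9–OK; 6-oxo) of the 19-acetoxy ethyl enol ether series | CC(=O)OC[C@@]1(C)C=C(OCC)C[C@]2(C)C([O-])=C(C)CC(=O)[C@H]12.[K+]
F8 | step 4 | 19-acetoxy enol triflate ketone (C8=C9–OTf; 6-oxo; C2=C3–OEt) | CC(=O)OC[C@@]1(C)C=C(OCC)C[C@]2(C)C(OS(=O)(=O)C(F)(F)F)=C(C)CC(=O)[C@H]12
F9 | step 4 | 19-acetoxy-6α-alcohol (C8=C9–OTf; C2=C3–OEt) | CC(=O)OC[C@@]1(C)C=C(OCC)C[C@]2(C)C(OS(=O)(=O)C(F)(F)F)=C(C)C[C@H](O)[C@H]12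
F10 | step 8 | (Z)-γ-hydroxy enoate: ethyl (2Z)-3-(hydroxymethyl)pent-2-enoate carrying the 19-acetoxy-2α,6α-dihydroxy decalin at C5 | CC(=O)OC[C@@]1(C)C[C@H](O)C[C@]2(C)C(CC/C(CO)=C/C(=O)OCC)=C(C)C[C@H](O)[C@H]12
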